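**Plan**
- Retrosynthesis: the ring bond C1–C2 and the ester C–OMe bond are undone together by putting the ester carbonyl carbon back between C1 and C2, which gives the six-membered 2-diazo-1,3-dione 11 and methanol. Then follow the diazo group, the ketone next to the carbinol (back to a secondary C–O), that C–O bond (oxa-Michael on an achiral p-quinol), and last the C2–hexadecyl bond (Grignard addition to a quinone monoketal).
- Forward: the chain is joined first to a commercial six-membered ring; oxygen and the diazo group are then placed on that ring; the cyclopentenone arises last, by contraction of the six-membered ring.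
- Enabling feature: the ring CH (C1) lies between the ring ketone C5 and the exocyclic ester carbonyl. The five ring carbons plus the ester carbon are therefore the six carbons of a cyclohex-4-ene-1,3-dione whose C2 can be made a carbene centre.
- Stereochemistry: C2 (carbinol) comes from a catalytic desymmetrisation of the two enantiotopic enone arms of the p-quinol (step 2) and is carried through the 1,2-shift with retention. C1 is set by thermodynamic equilibration of the β-keto ester (CO2Me trans to C16H33, cis to OH).

Key step: step 6

The TRIP antipode that leads to the (7aR) series in step 2 is assigned by a pilot run.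

**Step 1**
Reactants: 1 4,4-dimethoxycyclohexa-2,5-dien-1-one; 2 1-bromohexadecane
Product: 5 4-hexadecyl-4-hydroxycyclohexa-2,5-dien-1-one, via hexadecylmagnesium bromide 3 (not isolated), via ketal carbinol 4 (not isolated)
Conditions: Mg, THF, reflux; then 1, THF, −78 → 0 °C; then 1 M aq. HCl, 0 °C → rt
Reagents that add atoms: water (O)
Why: Grignard formation, 1,2-addition to the only free carbonyl of the quinone monoketal and acid hydrolysis of the dimethyl ketal should give the achiral p-quinol; no stereocentre is formed and the carbonyl oxygen of 5 comes from water.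

**Step 2**
Reactants: 5 4-hexadecyl-4-hydroxycyclohexa-2,5-dien-1-one; 6 3-methylbutanal
Product: 8 (2R,3aS,7aR)-7a-hexadecyl-2-(2-methylpropyl)-3a,7a-dihydro-2H-1,3-benzodioxol-5(4H)-one (cis-fused dioxolane on the cyclohexenone; acetal centre drawn as the expected exo isomer, its configuration is of no consequence), via hemiacetal 7 (not isolated)
Conditions: TRIP (5 mol %, the antipode that furnishes 8), 6 (3 equiv), ClCH2CH2Cl, 4 Å MS, 40 °C
Reagents that add atoms: none
Why: Chiral phosphoric acid-catalysed acetalisation/oxa-Michael cascade, in which the tertiary hydroxyl and 6 form hemiacetal 7 reversibly and the catalyst-bound hemiacetal hydroxyl adds 5-exo-trig to one of the two enantiotopic enone β-carbons; this should set the quaternary carbinol centre (7aR) by enantiotopic-group selection and the cis ring fusion by the geometry of the tether.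

**Step 3**
Reactants: 8 (2R,3aS,7aR)-7a-hexadecyl-2-(2-methylpropyl)-3a,7a-dihydro-2H-1,3-benzodioxol-5(4H)-one
Product: 9 (4R,5S)-4-hexadecyl-4,5-dihydroxycyclohex-2-en-1-one
Conditions: TsOH·H2O (5 mol %), MeOH, 0 °C → rt; aqueous work-up
Reagents that add atoms: none
Why: Acid-catalysed transacetalisation with methanol breaks only the bonds at the acetal carbon, so both ring C–O bonds keep their configuration; weak acid and low temperature are chosen to hold back β-elimination of the β-oxygen.

**Step 4**
Reactants: 9 (4R,5S)-4-hexadecyl-4,5-dihydroxycyclohex-2-en-1-one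
Product: 10 (6R)-6-hexadecyl-6-hydroxycyclohex-4-ene-1,3-dione (enolised vinylogous acid; not stored)
Conditions: IBX (1.5 equiv), EtOAc, 65 °C; filter; crude used at once
Reagents that add atoms: none
Why: IBX oxidation of a β-hydroxy ketone to the 1,3-dione; the tertiary alcohol has no carbinol hydrogen, IBX does not normally cleave 1,2-diols, and the quaternary stereocentre cannot enolise and so should stay intact.

**Step 5**
Reactants: 10 (6R)-6-hexadecyl-6-hydroxycyclohex-4-ene-1,3-dione
Product: 11 (6R)-2-diazo-6-hexadecyl-6-hydroxycyclohex-4-ene-1,3-dione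
Conditions: p-ABSA (1.1 equiv), Et3N (1.5 equiv), MeCN, 0 °C → rt
Reagents that add atoms: 4-acetamidobenzenesulfonyl azide (p-ABSA), CC(=O)Nc1ccc(cc1)S(=O)(=O)N=[N+]=[N-]
Why: Regitz diazo transfer to the doubly activated methylene of a cyclic 1,3-dione through its ammonium enolate; the quaternary stereocentre is not involved and the diazo group blocks further enolisation.

**Step 6**
Reactants: 11 (6R)-2-diazo-6-hexadecyl-6-hydroxycyclohex-4-ene-1,3-dione
Product: 14 methyl (1R,2R)-2-hexadecyl-2-hydroxy-5-oxocyclopent-3-ene-1-carboxylate, via acylketene 12 (not isolated), via enol 13 (not isolated)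
Conditions: hν (medium-pressure Hg lamp, Pyrex, λ > 300 nm), degassed MeOH, 0 °C; then MeOH, rt, no base; chromatography on neutral silica
Reagents that add atoms: methanol (CO)
Why: Irradiation expels N2 from the cyclic 2-diazo-1,3-dione, whose two acyl C–C bonds are both held anti-periplanar to the C–N2 bond, and the carbinol carbon C6 shifts from C1 to the diazo carbon C2 with retention (Wolff rearrangement), so that C1 leaves the ring as the ketene carbon of acylketene 12 and the six-membered ring contracts to the cyclopentenone. Methanol adds to 12 through the six-centre transition state that involves the neighbouring ring ketone and gives enol 13, which ketonises to 14. The closest known reaction type is the photochemical Wolff ring contraction of 2-diazocyclohexane-1,3-diones in alcohols to 2-oxocyclopentane-1-carboxylates; the five-membered ring is closed by the 1,2-shift itself (the C6–C2 bond forms as the C6–C1 bond breaks), not by a cyclisation. The new stereocentre C1 is set under thermodynamic control: it is the acidic CH of a β-keto ester, so both faces of protonation should converge through 13 on the isomer with CO2Me trans to the hexadecyl chain and cis (hydrogen-bonded) to OH, while C2 is carried over unchanged because the shift is suprafacial and no base is present to start a retro-aldol opening. The step needs the carbinol carbon to migrate and not the vinylic carbon C4 on the other carbonyl; this should be secured by the higher migratory aptitude of the sp3, tertiary, oxygen-substituted carbon (electron-rich σ bond with lone-pair assistance) over the sp2 carbon, whose bond to C3 is strengthened by enone conjugation that a shift would give up.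

**Compound list**
1 | 4,4-dimethoxycyclohexa-2,5-dien-1-one | COC1(OC)C=CC(=O)C=C1 | starting material
2 | 1-bromohexadecane | CCCCCCCCCCCCCCCCBr | starting material
3 | hexadecylmagnesium bromide | CCCCCCCCCCCCCCCC[Mg]Br | intermediate (not isolated)
4 | 1-hexadecyl-4,4-dimethoxycyclohexa-2,5-dien-1-ol | CCCCCCCCCCCCCCCCC1(O)C=CC(OC)(OC)C=C1 | intermediate (not isolated)
5 | 4-hexadecyl-4-hydroxycyclohexa-2,5-dien-1-one | CCCCCCCCCCCCCCCCC1(O)C=CC(=O)C=C1 | intermediate
6 | 3-methylbutanal | CC(C)CC=O | starting material
7 | 4-hexadecyl-4-(1-hydroxy-3-methylbutoxy)cyclohexa-2,5-dien-1-one (hemiacetal, both epimers in equilibrium) | CC(C)CC(O)OC1(CCCCCCCCCCCCCCCC)C=CC(=O)C=C1 | intermediate (not isolated)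
8 | (2R,3aS,7aR)-7a-hexadecyl-2-(2-methylpropyl)-3a,7a-dihydro-2H-1,3-benzodioxol-5(4H)-one | CCCCCCCCCCCCCCCC[C@]12O[C@H](CC(C)C)O[C@H]1CC(=O)C=C2 | intermediate
9 | (4R,5S)-4-hexadecyl-4,5-dihydroxycyclohex-2-en-1-one | CCCCCCCCCCCCCCCC[C@@]1(O)C=CC(=O)C[C@@H]1O | intermediate
10 | (6R)-6-hexadecyl-6-hydroxycyclohex-4-ene-1,3-dione | CCCCCCCCCCCCCCCC[C@@]1(O)C=CC(=O)CC1=O | intermediate
11 | (6R)-2-diazo-6-hexadecyl-6-hydroxycyclohex-4-ene-1,3-dione | CCCCCCCCCCCCCCCC[C@@]1(O)C=CC(=O)C(=[N+]=[N-])C1=O | intermediate
12 | (4R)-4-hexadecyl-4-hydroxy-5-(oxomethylidene)cyclopent-2-en-1-one | CCCCCCCCCCCCCCCC[C@@]1(O)C=CC(=O)C1=C=O | intermediate (not isolated)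
13 | methyl (5R)-5-hexadecyl-2,5-dihydroxycyclopenta-1,3-diene-1-carboxylate | CCCCCCCCCCCCCCCC[C@@]1(O)C=CC(O)=C1C(=O)OC | intermediate (not isolated)
14 | methyl (1R,2R)-2-hexadecyl-2-hydroxy-5-oxocyclopent-3-ene-1-carboxylate | CCCCCCCCCCCCCCCC[C@@]1(O)C=CC(=O)[C@@H]1C(=O)OC | target

**Count**
Total steps: 6. Longest linear sequence: 6 steps (from 1 or 2).

**Steps most likely to fail**

Step 6. The wrong acyl group may migrate (shift of the vinylic carbon in place of the carbinol carbon), or the enone product may degrade on over-irradiation. The fallback removes the choice by taking the enone carbonyl out of play. It sets out from 9 and comes back to the route at 14.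
- Ketalisation of the enone carbonyl (ethylene glycol, cat. PPTS, benzene, Dean–Stark; the double bond cannot move because the γ-carbon is quaternary) would give (8R,9S)-8-hexadecyl-1,4-dioxaspiro[4.5]dec-6-ene-8,9-diol F1.
- IBX oxidation of the secondary alcohol would give (8R)-8-hexadecyl-8-hydroxy-1,4-dioxaspiro[4.5]dec-6-en-9-one F2.
- Detrifluoroacetylative diazo transfer (LiHMDS, 2.2 equiv, THF, −78 °C, CF3CO2CH2CF3, then MsN3, Et3N, H2O, MeCN) would pass through the α-trifluoroacetyl ketone F3 (not isolated) and give (8R)-10-diazo-8-hexadecyl-8-hydroxy-1,4-dioxaspiro[4.5]dec-6-en-9-one F4, whose diazo carbon has only one acyl neighbour.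
- Photolysis in MeOH (the known ring contraction of 2-diazocyclohexanones) would give, through the ketene (7R)-7-hexadecyl-6-(oxomethylidene)-1,4-dioxaspiro[4.4]non-8-en-7-ol F5, the ester methyl (7R)-7-hexadecyl-7-hydroxy-1,4-dioxaspiro[4.4]non-8-ene-6-carboxylate F6 as a mixture of C6 epimers.
- Ketal hydrolysis (PPTS, acetone/H2O) would unveil the β-keto ester, whose C1 centre equilibrates as in step 6, to give 14.

Step 2. The catalyst may discriminate poorly between the two enone arms, or the cascade may be slow with the lipophilic C16 quinol. The fallback replaces asymmetric catalysis by resolution with recycling. It sets out from 5 and comes back at 8. The same cascade with achiral diphenyl phosphate would give racemic 8. Preparative chromatography on a chiral stationary phase would separate 8 from its antipode (2S,3aR,7aS)-7a-hexadecyl-2-(2-methylpropyl)-3a,7a-dihydro-2H-1,3-benzodioxol-5(4H)-one F7. F7 would be returned to 5 by DBU-induced β-elimination with loss of the aldehyde and recycled.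

Step 3. Acid may induce β-elimination of the β-alkoxy ketone (retro-oxa-Michael back to achiral 5) in competition with acetal exchange. The fallback avoids an acetal altogether. It sets out from 5 and comes back at 9. Phenylboronic acid and a cinchona-derived bifunctional amine–thiourea catalyst (boronic acid hemiester as hydroxide surrogate, intramolecular oxa-Michael addition) would give the cyclic boronate (3aS,7aR)-7a-hexadecyl-2-phenyl-3a,7a-dihydro-1,3,2-benzodioxaborol-5(4H)-one F8. F8 is cleaved under neutral conditions by transesterification with pinacol to give 9.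

**Further compounds**
F1 | step 6 | (8R,9S)-8-hexadecyl-1,4-dioxaspiro[4.5]dec-6-ene-8,9-diol | CCCCCCCCCCCCCCCC[C@@]1(O)C=CC2(OCCO2)C[C@@H]1O
F2 | step 6 | (8R)-8-hexadecyl-8-hydroxy-1,4-dioxaspiro[4.5]dec-6-en-9-one | CCCCCCCCCCCCCCCC[C@@]1(O)C=CC2(OCCO2)CC1=O
F3 | step 6 | (8R)-8-hexadecyl-8-hydroxy-10-(trifluoroacetyl)-1,4-dioxaspiro[4.5]dec-6-en-9-one (C10 epimers, not isolated) | CCCCCCCCCCCCCCCC[C@@]1(O)C=CC2(OCCO2)C(C(=O)C(F)(F)F)C1=O
F4 | step 6 | (8R)-10-diazo-8-hexadecyl-8-hydroxy-1,4-dioxaspiro[4.5]dec-6-en-9-one | CCCCCCCCCCCCCCCC[C@@]1(O)C=CC2(OCCO2)C(=[N+]=[N-])C1=O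
F5 | step 6 | (7R)-7-hexadecyl-6-(oxomethylidene)-1,4-dioxaspiro[4.4]non-8-en-7-ol (ketene, not isolated) | CCCCCCCCCCCCCCCC[C@@]1(O)C=CC2(OCCO2)C1=C=O
F6 | step 6 | methyl (7R)-7-hexadecyl-7-hydroxy-1,4-dioxaspiro[4.4]non-8-ene-6-carboxylate (C6 epimers) | CCCCCCCCCCCCCCCC[C@@]1(O)C=CC2(OCCO2)C1C(=O)OC
F7 | step 2 | (2S,3aR,7aS)-7a-hexadecyl-2-(2-methylpropyl)-3a,7a-dihydro-2H-1,3-benzodioxol-5(4H)-one | CCCCCCCCCCCCCCCC[C@@]12O[C@@H](CC(C)C)O[C@@H]1CC(=O)C=C2
F8 | step 3 | (3aS,7aR)-7a-hexadecyl-2-phenyl-3a,7a-dihydro-1,3,2-benzodioxaborol-5(4H)-one | CCCCCCCCCCCCCCCC[C@]12OB(c3ccccc3)O[C@H]1CC(=O)C=C2
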